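(The earlier runs and the new flask come from a simulation with made-up constants; scatter was added.)

1. I decide to follow one number through these flasks: the selectivity, which I call the Jo share, meaning Jo divided by Jo plus Ze, both as fractions of the Ym charged.

| setting | green | violet | Wednesday's | Monday's | Friday's | Thursday's | Saturday's |
|---|---|---|---|---|---|---|---|
| Ym | 0.088 M | 1.3 M | 0.10 M | 0.20 M | 0.40 M | 0.80 M | 1.5 M |
| remark | run made earlier | run made earlier |  |  |  |  |  |
| time |  |  | 3.0 min | 3.0 min | 3.0 min | 3.0 min | 3.0 min |

- green (time / s: Jo / %, Ze / %, Ym / %): 30.0: 1.5, 6.8, 37.5; 60.0: 3.2, 16.9, 13.7; 90.0: 4.5, 28.1, 5.5; 120: 5.5, 37.0, 1.7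
- violet (time / s: Jo / %, Ze / %, Ym / %): 10.0: 0, 0.9, 72.1; 25.0: 0.9, 5.2, 45.1; 50.0: 0.8, 14.5, 19.1; 120: 5.1, 37.1, 2.2

(standard deviation of a reading: 0.5 percentage points)

- steps that have been proposed: Ym -> Dx; Dx -> Jy; Jy -> Jo; Jy -> Ze; Ym -> Ze; Ym -> Jy
- "hardly changes" means that all values lie within two and a half points (for a concentration: within two and a half percent of the largest)

- share of Jo in all that became Jo or Ze for Wednesday's, Monday's, Friday's, Thursday's, Saturday's, in this order
- how that number moves from the first to the last of them (falls, then rises / rises all the way / rises, then falls / falls all the way / hardly changes)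

2. The green run's last reading, at 120 s, gives a Jo share of 12.9%. But that is one charge, and the question is about charge.

3. The violet run holds 14.8 times the green charge, and its last reading, at 120 s, gives 12.1%. Is that a real fall? The two Jo readings differ by 0.4 percentage points, less than the scatter of 0.5 points, and the Ze readings are 37.0% and 37.1%. So I see no effect of the charge, and I add the two readings together: Jo over Jo plus Ze, summed over both last readings, is the pooled share 12.5%.

4. Earlier readings object: green at 60.0 s gives 15.9%, violet at 50.0 s gives 5.23%. But Jo there is 3.2% in green and 0.8% in violet, against a scatter of 0.5 points, so I weigh these two shares lightly.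

5. A harder objection: at its last reading green still holds 55.8% of the charge outside Ym, Jo and Ze, presumably as Dx and Jy, so the level may still shift. I cannot compute that away. Violet holds 55.6%, though, so the two charges stand alike, and I trust the flatness more than the level. Saturday's charge is 1.15 times violet's, a short step beyond the runs. I commit to a flat row near the pooled share.

6. The forecast gives 12.7% at the five charges, hardly changes, holding that “the share should be independent of concentration and time”. Its number stands 0.20 points above mine.

7. The flasks give 13.3%, 13.3%, 13.3%, 13.3%, 13.3%: hardly changes, so the forecast held.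

    Ym → Dx (k = 0.0250 s⁻¹)
    Dx → Jy (k = 0.00580 s⁻¹)
    Jy → Jo (k = 0.00410 s⁻¹)
    Jy → Ze (k = 0.0250 s⁻¹)
    Ym → Ze (k = 0.00110 s⁻¹)
    Ym → Jy (k = 0.00660 s⁻¹)

In Wednesday's flask Jy has a half-life of 0.46 min at 0.352 min by the step to Ze, against 2.8 min by the step to Jo alone, which is 6.09 times as long. A reading ten times later makes no difference to that flask's share. The pooled share, applied to Wednesday's Ze of 51.3% at 3.00 min, gives a Jo of 7.33%, and the flask holds 7.86%. Applied to Saturday's Jo plus Ze at 30.0 min, it gives a Jo of 12.5%, and that flask holds 13.6%.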